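**An easy step.** I began with what a chain is worth. The average divides monomer in chains by chains begun, so if each initiator begins one chain (a guess, as no earlier run shows chains), complete conversion in summer or dusk gives 20.0 units. Once initiation is over, that figure times the share converted gives the average, and I assumed this held at the end of both flasks.

| flask | free monomer | transfer agent | initiator | remark | time |
|---|---|---|---|---|---|
| teal | 0.050 M | 0.50 mM | 10 mol% | run made earlier |  |
| summer | 0.050 M | 0.500 mM | 5 mol% |  | 5.0 h |
| dusk | 0.050 M | 0.500 mM | 5 mol% |  | 1.2 h |

teal run (percent of the free monomer charged)

| time / min | monomer in chains / % | free monomer / % |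
|---|---|---|
| 8.00 | 6 | 94 |
| 12.0 | 16 | 85 |
| 15.0 | 17 | 81 |
| 25.0 | 32 | 67 |
| 40.0 | 49 | 49 |
| 60.0 | 65 | 36 |
| 90.0 | 79 | 20 |

(each reading ± 1.5 percentage points)

- the average divides the monomer in chains by the number of chains begun, living and dead together
- steps under discussion: living end + transfer agent -> dead chain; free monomer + initiator -> living end + monomer in chains; initiator + monomer in chains -> spent initiator; free monomer + living end -> monomer in chains + living end
- the earlier runs do not show the number of chains; that part of a forecast is a guess
- no earlier run changes the charge of initiator; that part of a forecast is a guess

1. which of the two ends with the longer chains by the average number of monomer units in a chain (chains begun, living or dead) ("neither" if they lie within 10%) (summer / dusk / neither)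
2. average number of monomer units in a chain (chains begun, living or dead) at the end, summer
3. average number of monomer units in a chain (chains begun, living or dead) at the end, dusk

**Surviving ends.** The share converted depends on the ends that go on growing, so I wrote the balance of transfer agent, the limiting reagent of the killing step. Its 0.500 mM is less than the 2.50 mM of initiator. One transfer agent removes one living end, which leaves 2.00 mM in summer and dusk and 4.50 mM in teal: these are the surviving ends, initiator charged minus transfer agent charged.

**Teal's decay.** Teal read 20% free monomer at 90.0 min, which gives a first-order constant of 0.0179 min⁻¹, a reading with the scatter of 1.5 percentage points. I scaled it by surviving ends, to 0.00795 min⁻¹ for both new flasks. That too is a guess, as no earlier run changes initiator.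

**Turned round.** Summer and dusk share one charge and part by time. I reckoned 90.8% converted in summer, so 18.2 units, and 43.6% in dusk, so 8.71 units. For the two to lie within 10%, dusk would have to convert 81.7%, and my figure is less than that. Otherwise it would have to begin about half of summer's chains. I expected summer.

**The forecast.** The forecast named summer, with 19 for summer and 8.5 for dusk, holding that “Chains begun should therefore roughly equal the initiator charged”.

**The result.** Summer ended at 19.5 and dusk at 9.83, so the longer chains stood in summer. Living end in summer at 5.00 h was 0.00187 M, less than my surviving ends of 2.00 mM.

    living end + transfer agent → dead chain (kL = 0.316 M⁻¹ s⁻¹)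
    free monomer + initiator → living end + monomer in chains (k = 0.0271 M⁻¹ s⁻¹)
    initiator + monomer in chains → spent initiator (k = 0.0152 M⁻¹ s⁻¹)
    free monomer + living end → monomer in chains + living end, rate k4*[living end]*[free monomer] (k = 0.0785 M⁻¹ s⁻¹)

**The neighbour.** The neighbour is the dusk flask read at 3.0 h. It has the same surviving ends and the same constant, so I reckoned 76.1% converted and 15.2 units. That flask gave 16.7 units, with free monomer down to 20.4%.

The readings come from a simulation from invented constants, and the scatter is random.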